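**Retrosynthetic overview**

1. The target comes from the tricyclic triol by 13‑O‑acetylation and 8‑O‑angeloylation. The oxonane is closed last by a Ramberg–Bäcklund ring contraction: a ten‑membered cyclic sulfone with SO2 between C5 and C6 loses its sulfur atom and leaves the C5=C6 enol‑lactone double bond.
2. The ten‑membered sulfone comes from a C5 sulfinic acid condensing with the 5‑hydroxybutenolide (pseudo‑acid) at C6, a reversible C6–S bond formation. The butenolide comes from a 3,4‑disubstituted furan and singlet oxygen.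
3. C8–C9 comes from a furyl‑dithiane anion opening a C9/C10 epoxide, and C8 is set by transfer hydrogenation. The tetrahydrofuran with C1, C4 and C10 comes from (S)‑linalool by allylic oxidation, Sharpless epoxidation and 5‑exo epoxide opening.
4. Ring order: tetrahydrofuran (step 5), butenolide (step 14), temporary ten‑membered thia‑ring (step 15), oxonane (step 16).
5. Enabling feature: C6, the atom shared by butenolide and oxonane. It is the acetal‑level carbon of the lactone and one end of the only C=C of the nine‑membered ring (C5=C6), so it can carry a sulfonyl group as an S,O‑acetal with an acidic C6–H (aromatic 2‑oxidofuran anion).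

Key step: step 16

Numbering used in the names: tetrahydrofuran = O, C1(H), C2, C3, C4(CH3); C5=C6 = enol‑lactone double bond; C7 and C11 = butenolide alkene carbons; C12 = lactone C=O; C13 = CH2O on C11; C8 = angelate carbinol; C9 = CH2 between C8 and C10; C10 = tertiary carbinol.

Remark: read from the SMILES, the target is 1S,4S,8S,10R, and the C1–C10 and C4–C5 bonds leave the tetrahydrofuran from opposite faces. The route builds exactly this arrangement; because it makes the nine‑membered ring tight, the ring is closed at ten‑membered size and then contracted.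

**Route**

Step 1
Reactants: 1 furan-3,4-diyldimethanol
Product: 2 [4-({[tert-butyl(dimethyl)silyl]oxy}methyl)furan-3-yl]methanol
Conditions: NaH (1.0 equiv), THF, 0 °C; TBSCl (1.0 equiv), rt
Reagents that add atoms: tert-butyl(chloro)dimethylsilane CC(C)(C)[Si](C)(C)Cl
Why: One equivalent of NaH and silylation of the poorly soluble mono‑alkoxide should give the mono‑silyl ether of the symmetric diol (Williamson‑type O‑silylation).

Step 2
Reactants: 2 [4-({[tert-butyl(dimethyl)silyl]oxy}methyl)furan-3-yl]methanol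
Product: 3 4-({[tert-butyl(dimethyl)silyl]oxy}methyl)furan-3-carbaldehyde
Conditions: MnO2, CH2Cl2, rt
Reagents that add atoms: none
Why: MnO2 oxidises the remaining furylmethyl (heterobenzylic) alcohol to the aldehyde and leaves silyl ether and furan alone.

Step 3
Reactants: 3 4-({[tert-butyl(dimethyl)silyl]oxy}methyl)furan-3-carbaldehyde
Product: 4 2-[4-({[tert-butyl(dimethyl)silyl]oxy}methyl)furan-3-yl]-1,3-dithiane
Conditions: HS(CH2)3SH, BF3·OEt2 (cat.), CH2Cl2, −40 → −20 °C
Reagents that add atoms: propane-1,3-dithiol SCCCS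
Why: Lewis‑acid‑catalysed dithioacetalisation turns the aldehyde into the 1,3‑dithiane that serves as acyl‑anion precursor for C8; the low temperature keeps the silyl ether.

Step 4
Reactants: 5 (S)-(+)-linalool
Product: 6 (2E,6S)-2,6-dimethylocta-2,7-diene-1,6-diol
Conditions: SeO2 (cat.), t-BuOOH, CH2Cl2, rt
Reagents that add atoms: tert-butyl hydroperoxide CC(C)(C)OO
Why: Selenium dioxide allylic oxidation (ene reaction, then [2,3] shift) hydroxylates the E‑methyl group of the trisubstituted alkene and leaves the tertiary vinyl carbinol alone; the stereocentre of 5 becomes C4.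

Step 5
Reactants: 6 (2E,6S)-2,6-dimethylocta-2,7-diene-1,6-diol
Product: 8 (2R)-2-[(2S,5S)-5-ethenyl-5-methyloxolan-2-yl]propane-1,2-diol, via epoxy alcohol 7 (not isolated)
Conditions: Ti(Oi-Pr)4 (cat.), D-(−)-diethyl tartrate (cat.), t-BuOOH, 4 Å MS, CH2Cl2, −20 °C; then CSA (cat.), 0 °C → rt
Reagents that add atoms: tert-butyl hydroperoxide CC(C)(C)OO
Why: Sharpless asymmetric epoxidation of the primary allylic alcohol with D‑(−)‑tartrate should give the (2R,3R)‑epoxide 7 by reagent control, and acid lets the C4 hydroxyl open it 5‑exo at the carbon remote from CH2OH with inversion, which sets C1 (S) and C10 (R) and closes the tetrahydrofuran with the side chain trans to the vinyl group.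

Step 6
Reactants: 8 (2R)-2-[(2S,5S)-5-ethenyl-5-methyloxolan-2-yl]propane-1,2-diol
Product: 10 (2S,5S)-2-ethenyl-2-methyl-5-[(2R)-2-methyloxiran-2-yl]oxolane, via primary tosylate 9 (not isolated)
Conditions: NaH (2.2 equiv), THF, 0 °C; N-tosylimidazole, 0 °C → rt
Reagents that add atoms: none
Why: The primary alkoxide is tosylated selectively and the tertiary alkoxide closes the epoxide by intramolecular Williamson substitution at the primary carbon, so C10 keeps its configuration.

Step 7
Reactants: 4 2-[4-({[tert-butyl(dimethyl)silyl]oxy}methyl)furan-3-yl]-1,3-dithiane; 10 (2S,5S)-2-ethenyl-2-methyl-5-[(2R)-2-methyloxiran-2-yl]oxolane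
Product: 12 (2R)-1-{2-[4-({[tert-butyl(dimethyl)silyl]oxy}methyl)furan-3-yl]-1,3-dithian-2-yl}-2-[(2S,5S)-5-ethenyl-5-methyloxolan-2-yl]propan-2-ol, via lithiated dithiane 11 (not isolated)
Conditions: 4, n-BuLi, THF, −30 °C; then 10, DMPU, −30 °C → rt; aq. NH4Cl
Reagents that add atoms: none
Why: Corey–Seebach alkylation: the 2‑lithio‑1,3‑dithiane opens the 2,2‑disubstituted epoxide at its CH2 end (C9), which forms the C8–C9 bond and frees the C10 tertiary alcohol with its configuration untouched.

Step 8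
Reactants: 12 dithiane adduct
Product: 13 (3R)-1-[4-({[tert-butyl(dimethyl)silyl]oxy}methyl)furan-3-yl]-3-[(2S,5S)-5-ethenyl-5-methyloxolan-2-yl]-3-hydroxybutan-1-one
Conditions: MeI, CaCO3, MeCN–H2O (9:1), 45 °C
Reagents that add atoms: water O
Why: S‑Methylation makes the dithiane a leaving group and buffered hydrolysis releases the C8 ketone (alkylative dithioacetal hydrolysis) under conditions that spare furan, alkene and silyl ether.

Step 9
Reactants: 13 β-hydroxy furyl ketone
Product: 14 (1S,3R)-1-[4-({[tert-butyl(dimethyl)silyl]oxy}methyl)furan-3-yl]-3-[(2S,5S)-5-ethenyl-5-methyloxolan-2-yl]butane-1,3-diol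
Conditions: RuCl(p-cymene)[(S,S)-TsDPEN] (cat.), HCO2H–Et3N (5:2), rt
Reagents that add atoms: none
Why: Noyori asymmetric transfer hydrogenation of the heteroaryl ketone: the (S,S)‑catalyst should give the (S)‑carbinol with the furyl group as the directing aryl substituent, so C8 is set by reagent control.

Step 10
Reactants: 14 diol
Product: 15 O8,O10,O13-tris(tert-butyldimethylsilyl) ether of the furyl triol (1S,4S,8S,10R; vinyl on C4)
Conditions: TBSOTf, 2,6-lutidine, CH2Cl2, 0 °C → rt
Reagents that add atoms: tert-butyldimethylsilyl trifluoromethanesulfonate CC(C)(C)[Si](C)(C)OS(=O)(=O)C(F)(F)F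
Why: The silyl triflate silylates the secondary and the tertiary hydroxyl so that neither can later form a cyclic acetal with C6 or be deprotonated (O‑silylation).

Step 11
Reactants: 15 tris-silyl ether
Product: 18 C5 primary alcohol (vinyl of 15 replaced by CH2OH), via vicinal diol 16 (not isolated), via aldehyde 17 (not isolated)
Conditions: OsO4 (cat.), NaIO4, 2,6-lutidine, dioxane–H2O, rt; then NaBH4, MeOH, 0 °C
Reagents that add atoms: sodium periodate (terminal oxidant and oxygen source via OsO4) [Na+].[O-]I(=O)(=O)=O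
Why: Lemieux–Johnson oxidation cleaves the terminal vinyl group (the aromatic furan reacts far more slowly with OsO4) and borohydride reduces the non‑enolisable C5 aldehyde to the primary alcohol.

Step 12
Reactants: 18 C5 primary alcohol
Product: 20 C5 sulfide (C4–CH2–S–CH2CH2CO2CH3), via triflate 19 (not isolated)
Conditions: Tf2O, 2,6-lutidine, CH2Cl2, −78 °C; then HS(CH2)2CO2Me, Cs2CO3, DMF, −40 → 0 °C
Reagents that add atoms: methyl 3-sulfanylpropanoate COC(=O)CCS
Why: The primary triflate is displaced by the soft thiolate (SN2 at a CH2 next to a fully substituted ether carbon, as in displacements of ketose C1 triflates), which puts the future ring sulfur on C5 in masked form.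

Step 13
Reactants: 20 C5 sulfide
Product: 21 C5 sulfone (C4–CH2–SO2–CH2CH2CO2CH3)
Conditions: TPAP (cat.), NMO, 4 Å MS, MeCN, rt
Reagents that add atoms: 4-methylmorpholine N-oxide C[N+]1([O-])CCOCC1
Why: Ley–Griffith conditions oxidise the sulfide to the sulfone and should leave the furan untouched; the β‑sulfonyl ester is a base‑releasable sulfinate.

Step 14
Reactants: 21 C5 sulfone
Product: 23 5-hydroxybutenolide (C12 lactone C=O, C6 hemiacetal, epimers at C6), via endoperoxide 22 (not isolated)
Conditions: O2, hν (visible), Rose Bengal (cat.), i-Pr2NEt, CH2Cl2, −78 °C → rt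
Reagents that add atoms: dioxygen O=O
Why: [4+2] addition of singlet oxygen gives endoperoxide 22, and the hindered amine should remove the bridgehead H at C12 (flanked only by CH2OTBS) rather than at C6 (shielded by the branched C8 substituent) in a Kornblum–DeLaMare fragmentation, so C12 becomes the lactone carbonyl and C6 the hemiacetal.

Step 15
Reactants: 23 5-hydroxybutenolide
Product: 25 ten-membered cyclic sulfone (SO2 bridges C5 and C6; epimers at C6), via sulfinic acid 24 (not isolated)
Conditions: NaOMe, MeOH–THF, 0 °C → rt; then AcOH, toluene, 4 Å MS, 50 °C, high dilution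
Reagents that add atoms: none
Why: Methoxide releases the C5 sulfinate by retro‑Michael loss of methyl acrylate, and on acidification the sulfinic acid condenses with the pseudo‑acid at C6 (as 2‑formylbenzoic acid gives 3‑sulfonylphthalides), a reversible C–S bond formation that should close the ten‑membered ring under thermodynamic control.

Step 16
Reactants: 25 ten-membered cyclic sulfone
Product: 28 tris-TBS ether of the tricyclic triol (oxonane closed; 5E enol lactone; 1S,4S,8S,10R), via C5 chloride 26 (not isolated), via episulfone 27 (not isolated)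
Conditions: LDA (2.1 equiv), THF, −78 °C; C2Cl6 (1.0 equiv), −78 → 0 °C
Reagents that add atoms: none
Why: Proposed new method: the first equivalent of LDA removes the doubly activated C6–H (giving an aromatic 2‑oxidofuran that also masks the lactone carbonyl and takes away the acidity of C8–H), the second removes an α′‑H at C5, and one equivalent of C2Cl6 chlorinates the more basic C5 carbanion to 26, whose remaining carbanion displaces chloride 3‑exo‑tet to episulfone 27; cheletropic loss of SO2 then turns the ten‑membered thia‑ring into the oxonane by making the C5–C6 σ and π bonds (ring contraction, the sulfur atom is deleted). The closest known reaction types are the Ramberg–Bäcklund contraction of medium and large cyclic sulfones to cycloalkenes with in situ halogenation and the Ramberg–Bäcklund synthesis of exocyclic enol ethers from anomeric (S,O‑acetal) sulfones; not yet shown are a lactone acetal carbon as sulfone terminus and the preformed α,α′‑dianion. The oxonane is closed by a 1,3‑elimination/extrusion sequence and not by a macrocyclisation, so the strain of the trans‑bridged nine‑membered ring is paid by the irreversible loss of SO2. No stereocentre is formed (C6 and the transient C5–Cl centre disappear) and the alkene geometry is controlled by the ring: inside a ten‑membered ring only the episulfone with C4 and C7 cis can form, and its stereospecific SO2 loss gives C5=C6 with C4 cis to C7, which is the E enol lactone of the target. The step needs a site‑selective second deprotonation and a single halogenation: the sulfone directs the base to C5, the oxidofuran protects C8–H, C9–H and the lactone, and should chlorine end up on C6 instead, the C5 carbanion closes the same episulfone.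

Step 17
Reactants: 28 tris-TBS ether
Product: 29 tricyclic triol (free OH at C8, C10 and C13)
Conditions: HF·pyridine, pyridine–THF, 0 °C → rt
Reagents that add atoms: none
Why: Fluoride cleaves the three silyl ethers under mildly acidic conditions that the enol lactone should tolerate (desilylation).

Step 18
Reactants: 29 tricyclic triol
Product: 30 13-O-acetate
Conditions: Ac2O (1.1 equiv), 2,4,6-collidine, CH2Cl2, −20 °C
Reagents that add atoms: acetic anhydride CC(=O)OC(C)=O
Why: Acylation should discriminate the primary allylic C13 hydroxyl from the hindered secondary C8 and the tertiary C10 hydroxyl (selective O‑acetylation).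

Step 19
Reactants: 30 13-O-acetate
Product: 31 target
Conditions: angelic acid, 2,4,6-trichlorobenzoyl chloride, Et3N, toluene, rt; then 30, toluene, 80 °C
Reagents that add atoms: angelic acid C/C=C(/C)C(=O)O
Why: Mixed‑anhydride (Yamaguchi‑type) esterification without DMAP should transfer the angeloyl group to the secondary C8 hydroxyl without Z‑to‑E isomerisation, and the tertiary C10 hydroxyl does not react.

**Compound list**

1 | furan-3,4-diyldimethanol | OCc1cocc1CO | starting material
2 | [4-({[tert-butyl(dimethyl)silyl]oxy}methyl)furan-3-yl]methanol | CC(C)(C)[Si](C)(C)OCc1cocc1CO | intermediate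
3 | 4-({[tert-butyl(dimethyl)silyl]oxy}methyl)furan-3-carbaldehyde | CC(C)(C)[Si](C)(C)OCc1cocc1C=O | intermediate
4 | 2-[4-({[tert-butyl(dimethyl)silyl]oxy}methyl)furan-3-yl]-1,3-dithiane | CC(C)(C)[Si](C)(C)OCc1cocc1C1SCCCS1 | intermediate
5 | (S)-(+)-linalool, (3S)-3,7-dimethylocta-1,6-dien-3-ol | CC(C)=CCC[C@@](C)(C=C)O | starting material
6 | (2E,6S)-2,6-dimethylocta-2,7-diene-1,6-diol | OC/C(C)=C/CC[C@@](C)(C=C)O | intermediate
7 | [(2R,3R)-3-[(3S)-3-hydroxy-3-methylpent-4-en-1-yl]-2-methyloxiran-2-yl]methanol (not isolated) | OC[C@@]1(C)O[C@@H]1CC[C@@](C)(C=C)O | intermediate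
8 | (2R)-2-[(2S,5S)-5-ethenyl-5-methyloxolan-2-yl]propane-1,2-diol | OC[C@@](C)(O)[C@@H]1CC[C@@](C)(C=C)O1 | intermediate
9 | (2R)-2-[(2S,5S)-5-ethenyl-5-methyloxolan-2-yl]-2-hydroxypropyl 4-methylbenzenesulfonate (not isolated) | Cc1ccc(cc1)S(=O)(=O)OC[C@@](C)(O)[C@@H]1CC[C@@](C)(C=C)O1 | intermediate
10 | (2S,5S)-2-ethenyl-2-methyl-5-[(2R)-2-methyloxiran-2-yl]oxolane | C[C@@]1(CO1)[C@@H]2CC[C@@](C)(C=C)O2 | intermediate
11 | 2-lithio derivative of dithiane 4 (not isolated) | CC(C)(C)[Si](C)(C)OCc1cocc1C1([Li])SCCCS1 | intermediate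
12 | (2R)-1-{2-[4-({[tert-butyl(dimethyl)silyl]oxy}methyl)furan-3-yl]-1,3-dithian-2-yl}-2-[(2S,5S)-5-ethenyl-5-methyloxolan-2-yl]propan-2-ol | CC(C)(C)[Si](C)(C)OCc1cocc1C1(SCCCS1)C[C@@](C)(O)[C@@H]2CC[C@@](C)(C=C)O2 | intermediate
13 | (3R)-1-[4-({[tert-butyl(dimethyl)silyl]oxy}methyl)furan-3-yl]-3-[(2S,5S)-5-ethenyl-5-methyloxolan-2-yl]-3-hydroxybutan-1-one | CC(C)(C)[Si](C)(C)OCc1cocc1C(=O)C[C@@](C)(O)[C@@H]2CC[C@@](C)(C=C)O2 | intermediate
14 | (1S,3R)-1-[4-({[tert-butyl(dimethyl)silyl]oxy}methyl)furan-3-yl]-3-[(2S,5S)-5-ethenyl-5-methyloxolan-2-yl]butane-1,3-diol | O[C@H](c1cocc1CO[Si](C)(C)C(C)(C)C)C[C@@](C)(O)[C@@H]2CC[C@@](C)(C=C)O2 | intermediate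
15 | O8,O10,O13-tris-TBS ether of 14 (C8 S; C10 R; C1 S; C4 S; vinyl on C4) | CC(C)(C)[Si](C)(C)O[C@H](c1cocc1CO[Si](C)(C)C(C)(C)C)C[C@@](C)(O[Si](C)(C)C(C)(C)C)[C@@H]2CC[C@@](C)(C=C)O2 | intermediate
16 | vicinal diol from the vinyl group of 15 (1,2-dihydroxyethyl on C4; epimers at the new carbinol; not isolated) | CC(C)(C)[Si](C)(C)O[C@H](c1cocc1CO[Si](C)(C)C(C)(C)C)C[C@@](C)(O[Si](C)(C)C(C)(C)C)[C@@H]2CC[C@@](C)(C(O)CO)O2 | intermediate
17 | C5 aldehyde (CHO on C4; not isolated) | CC(C)(C)[Si](C)(C)O[C@H](c1cocc1CO[Si](C)(C)C(C)(C)C)C[C@@](C)(O[Si](C)(C)C(C)(C)C)[C@@H]2CC[C@@](C)(C=O)O2 | intermediate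
18 | C5 primary alcohol (CH2OH on C4) | CC(C)(C)[Si](C)(C)O[C@H](c1cocc1CO[Si](C)(C)C(C)(C)C)C[C@@](C)(O[Si](C)(C)C(C)(C)C)[C@@H]2CC[C@@](C)(CO)O2 | intermediate
19 | C5 triflate of 18 (not isolated) | CC(C)(C)[Si](C)(C)O[C@H](c1cocc1CO[Si](C)(C)C(C)(C)C)C[C@@](C)(O[Si](C)(C)C(C)(C)C)[C@@H]2CC[C@@](C)(COS(=O)(=O)C(F)(F)F)O2 | intermediate
20 | C5 sulfide (C4–CH2–S–CH2CH2CO2CH3) | CC(C)(C)[Si](C)(C)O[C@H](c1cocc1CO[Si](C)(C)C(C)(C)C)C[C@@](C)(O[Si](C)(C)C(C)(C)C)[C@@H]2CC[C@@](C)(CSCCC(=O)OC)O2 | intermediate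
21 | C5 sulfone (C4–CH2–SO2–CH2CH2CO2CH3) | CC(C)(C)[Si](C)(C)O[C@H](c1cocc1CO[Si](C)(C)C(C)(C)C)C[C@@](C)(O[Si](C)(C)C(C)(C)C)[C@@H]2CC[C@@](C)(CS(=O)(=O)CCC(=O)OC)O2 | intermediate
22 | furan endoperoxide of 21 (2,3,7-trioxabicyclo[2.2.1]hept-5-ene; not isolated) | CC(C)(C)[Si](C)(C)O[C@H](C1=C(CO[Si](C)(C)C(C)(C)C)C3OOC1O3)C[C@@](C)(O[Si](C)(C)C(C)(C)C)[C@@H]2CC[C@@](C)(CS(=O)(=O)CCC(=O)OC)O2 | intermediate
23 | 5-hydroxybutenolide (C12 C=O; C6 hemiacetal; epimers at C6) with the C5 sulfone | CC(C)(C)[Si](C)(C)O[C@H](C1=C(CO[Si](C)(C)C(C)(C)C)C(=O)OC1O)C[C@@](C)(O[Si](C)(C)C(C)(C)C)[C@@H]2CC[C@@](C)(CS(=O)(=O)CCC(=O)OC)O2 | intermediate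
24 | C5 sulfinic acid of the 5-hydroxybutenolide (not isolated) | CC(C)(C)[Si](C)(C)O[C@H](C1=C(CO[Si](C)(C)C(C)(C)C)C(=O)OC1O)C[C@@](C)(O[Si](C)(C)C(C)(C)C)[C@@H]2CC[C@@](C)(CS(=O)O)O2 | intermediate
25 | ten-membered cyclic sulfone (SO2 between C5 and C6; C6 is the lactone acetal carbon; epimers at C6) | CC(C)(C)[Si](C)(C)O[C@H]1C[C@@](C)(O[Si](C)(C)C(C)(C)C)[C@@H]2CC[C@@](C)(CS(=O)(=O)C3OC(=O)C(CO[Si](C)(C)C(C)(C)C)=C31)O2 | intermediate
26 | C5-chloro derivative of 25 (not isolated) | CC(C)(C)[Si](C)(C)O[C@H]1C[C@@](C)(O[Si](C)(C)C(C)(C)C)[C@@H]2CC[C@@](C)(C(Cl)S(=O)(=O)C3OC(=O)C(CO[Si](C)(C)C(C)(C)C)=C31)O2 | intermediate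
27 | episulfone (thiirane 1,1-dioxide across C5 and C6; not isolated) | CC(C)(C)[Si](C)(C)O[C@H]1C[C@@](C)(O[Si](C)(C)C(C)(C)C)[C@@H]2CC[C@@](C)(C4C3(OC(=O)C(CO[Si](C)(C)C(C)(C)C)=C31)S4(=O)=O)O2 | intermediate
28 | O8,O10,O13-tris-TBS ether of the tricyclic triol (5E enol lactone; 1S,4S,8S,10R) | CC(C)(C)[Si](C)(C)O[C@H]1C[C@@](C)(O[Si](C)(C)C(C)(C)C)[C@@H]2CC[C@@](C)(/C=C3/OC(=O)C(CO[Si](C)(C)C(C)(C)C)=C31)O2 | intermediate
29 | tricyclic triol (OH at C8, C10 and C13) | O[C@H]1C[C@@](C)(O)[C@@H]2CC[C@@](C)(/C=C3/OC(=O)C(CO)=C31)O2 | intermediate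
30 | 13-O-acetate of the triol | O[C@H]1C[C@@](C)(O)[C@@H]2CC[C@@](C)(/C=C3/OC(=O)C(COC(C)=O)=C31)O2 | intermediate
31 | CNP0162854.1 (8-O-angelate; 13-O-acetate) | C/C=C(/C)C(=O)O[C@H]1C[C@@](C)(O)[C@@H]2CC[C@@](C)(/C=C3/OC(=O)C(COC(C)=O)=C31)O2 | target

**Step count and risk**

Total steps: 19. Longest linear sequence: 16 steps (steps 4–19 from 5, or steps 1–3 and 7–19 from 1).

The three steps most likely to fail:

Step 16 (Proposed new method). What may go wrong: halogen transfer back from the α‑halo sulfone to the oxidofuran, double halogenation, or opening of the lactone before the 1,3‑elimination, so that no episulfone forms. The fallback uses known chemistry and closes the oxonane directly by olefination. It sets out from 15, which is photooxygenated as in step 14 through the endoperoxide F1 to the 5‑hydroxybutenolide F2. Dimethyl phosphite (NaOMe cat., then MsOH; Abramov addition to the ring‑opened aldehyde and relactonisation, as in the preparation of phthalide‑3‑phosphonates) gives the C6 phosphonate F3. Ozonolysis of the vinyl group (O3, CH2Cl2, −78 °C; PPh3) goes through the ozonide F4 to the C5 aldehyde F5. An intramolecular Horner–Wadsworth–Emmons olefination (LiCl, DBU, MeCN, high dilution) should then form C5=C6, and the route is rejoined at 28.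

Step 15. What may go wrong: disproportionation of the free sulfinic acid, or oligomerisation instead of closure of the ten‑membered ring. The fallback brings sulfur in at the thiol level and oxidises after ring closure. It sets out from 18: the triflate 19 is displaced with potassium thioacetate to give the thioacetate F6. Photooxygenation as in step 14, via the endoperoxide F7, gives the hydroxybutenolide F8. Methanolysis (K2CO3, MeOH) frees the thiol F9, and acid‑catalysed condensation of thiol and pseudo‑acid (CSA, CH2Cl2, 4 Å MS, high dilution; known for 5‑alkylthio‑butenolides) closes the cyclic S,O‑acetal sulfide F10. Oxidation with mCPBA returns to the route at 25.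

Step 14. What may go wrong: poor site selectivity in the base‑induced fragmentation of the endoperoxide, giving the regioisomeric hydroxybutenolide with C6 as the carbonyl. The fallback fixes the regiochemistry with silicon before the oxidation. It sets out from 21: iridium‑catalysed C–H silylation ([Ir(cod)OMe]2, dtbpy, Et3SiH, norbornene) at the less hindered furan α‑position should give the C12‑triethylsilyl furan F11, whose regiochemistry can be checked and purified at the furan stage. Photooxygenation of the 2‑silylfuran without base, via the silyl endoperoxide F12 (silyl shift from C12 to the peroxide oxygen makes C12 the carbonyl), returns to the route at 23.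

Further compounds
F1 | step 16 | furan endoperoxide of 15 | CC(C)(C)[Si](C)(C)O[C@H](C1=C(CO[Si](C)(C)C(C)(C)C)C3OOC1O3)C[C@@](C)(O[Si](C)(C)C(C)(C)C)[C@@H]2CC[C@@](C)(C=C)O2
F2 | step 16 | 5-hydroxybutenolide with the vinyl group on C4 (epimers at C6) | CC(C)(C)[Si](C)(C)O[C@H](C1=C(CO[Si](C)(C)C(C)(C)C)C(=O)OC1O)C[C@@](C)(O[Si](C)(C)C(C)(C)C)[C@@H]2CC[C@@](C)(C=C)O2
F3 | step 16 | C6 dimethyl phosphonate of the butenolide (vinyl on C4) | CC(C)(C)[Si](C)(C)O[C@H](C1=C(CO[Si](C)(C)C(C)(C)C)C(=O)OC1P(=O)(OC)OC)C[C@@](C)(O[Si](C)(C)C(C)(C)C)[C@@H]2CC[C@@](C)(C=C)O2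
F4 | step 16 | ozonide (1,2,4-trioxolane) of F3 | CC(C)(C)[Si](C)(C)O[C@H](C1=C(CO[Si](C)(C)C(C)(C)C)C(=O)OC1P(=O)(OC)OC)C[C@@](C)(O[Si](C)(C)C(C)(C)C)[C@@H]2CC[C@@](C)(C3OCOO3)O2
F5 | step 16 | C5 aldehyde with the C6 phosphonate | CC(C)(C)[Si](C)(C)O[C@H](C1=C(CO[Si](C)(C)C(C)(C)C)C(=O)OC1P(=O)(OC)OC)C[C@@](C)(O[Si](C)(C)C(C)(C)C)[C@@H]2CC[C@@](C)(C=O)O2
F6 | step 15 | C5 thioacetate (furan stage) | CC(C)(C)[Si](C)(C)O[C@H](c1cocc1CO[Si](C)(C)C(C)(C)C)C[C@@](C)(O[Si](C)(C)C(C)(C)C)[C@@H]2CC[C@@](C)(CSC(C)=O)O2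
F7 | step 15 | furan endoperoxide of F6 | CC(C)(C)[Si](C)(C)O[C@H](C1=C(CO[Si](C)(C)C(C)(C)C)C3OOC1O3)C[C@@](C)(O[Si](C)(C)C(C)(C)C)[C@@H]2CC[C@@](C)(CSC(C)=O)O2
F8 | step 15 | 5-hydroxybutenolide with the C5 thioacetate | CC(C)(C)[Si](C)(C)O[C@H](C1=C(CO[Si](C)(C)C(C)(C)C)C(=O)OC1O)C[C@@](C)(O[Si](C)(C)C(C)(C)C)[C@@H]2CC[C@@](C)(CSC(C)=O)O2
F9 | step 15 | 5-hydroxybutenolide with the free C5 thiol | CC(C)(C)[Si](C)(C)O[C@H](C1=C(CO[Si](C)(C)C(C)(C)C)C(=O)OC1O)C[C@@](C)(O[Si](C)(C)C(C)(C)C)[C@@H]2CC[C@@](C)(CS)O2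
F10 | step 15 | ten-membered cyclic S,O-acetal sulfide (S between C5 and C6) | CC(C)(C)[Si](C)(C)O[C@H]1C[C@@](C)(O[Si](C)(C)C(C)(C)C)[C@@H]2CC[C@@](C)(CSC3OC(=O)C(CO[Si](C)(C)C(C)(C)C)=C31)O2
F11 | step 14 | C12-triethylsilyl furan derived from 21 | CC(C)(C)[Si](C)(C)O[C@H](c1coc([Si](CC)(CC)CC)c1CO[Si](C)(C)C(C)(C)C)C[C@@](C)(O[Si](C)(C)C(C)(C)C)[C@@H]2CC[C@@](C)(CS(=O)(=O)CCC(=O)OC)O2
F12 | step 14 | endoperoxide of the silylfuran F11 | CC(C)(C)[Si](C)(C)O[C@H](C1=C(CO[Si](C)(C)C(C)(C)C)C3([Si](CC)(CC)CC)OOC1O3)C[C@@](C)(O[Si](C)(C)C(C)(C)C)[C@@H]2CC[C@@](C)(CS(=O)(=O)CCC(=O)OC)O2
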